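**Plan**

- Retrosynthesis: the two O–Si bonds are cut first, then the C1–C2 bond of the decalin together with C8a–H. This opens the ether-bearing ring to an aryl enol ether and an exocyclic C-8a methylene. Further cuts: the enol-ether C=CH2 (back to an aryl ester), the ester C–O bond (honokiol + seco acid), C8a=CH2, the tertiary C–OH bond, and C4a–C4 (methyl acrylate + dihydrocarvone).
- Enabling feature: C-2 carries CH3, O-aryl and the C-3 methylene, which is the substituent set of a methylenated aryl ester carbon. C-1 is a CH2 between C-2 and the tertiary C-8a–H, the imprint of an exocyclic C-8a=CH2 that attacked a C-2 cation and then accepted hydride.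
- Forward: the carvone ring becomes ring C4a–C5–C6–C7–C8–C8a. The C4–C3–C2 chain is attached at C-4a by Michael addition, and honokiol is joined as an ester. Ring C1–C2–C3–C4–C4a–C8a is the only ring made and closes in step 10.
- Stereochemistry: C-7 comes from (R)-carvone and C-4a from the (R)-1-phenylethylamine auxiliary. C-2 and C-8a come from the chair closure and axial hydride delivery of step 10.

Key step: step 10

Remark: decalin locants are C-2 (CH3, O-aryl), C-4a (CH3), C-7 (CMe2OH), C-8a (H); in this numbering the target is (2R,4aS,7R,8aS). Mono-silylation of honokiol is assumed to favour the 4'-hydroxyl.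

**Route**

Step 1
Reactants: 1 (R)-carvone
Product: 3 (5R)-dihydrocarvone as a mixture of C-2 epimers, via lithium enolate 2 (not isolated)
Conditions: L-Selectride (1.1 equiv), THF, −78 °C; then H2O
Reagents that add atoms: none
Why: Conjugate (1,4-) hydride reduction: L-Selectride adds hydride to the unsubstituted β-carbon of cyclohexenones such as carvone and not to the isolated isopropenyl group, C-5 is untouched, and the C-2 epimer mixture formed on protonation of enolate 2 does not matter because that centre is planarised in step 2.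

Step 2
Reactants: 3 (5R)-dihydrocarvone; 4 (R)-1-phenylethylamine; 5 methyl acrylate
Product: 8 methyl 3-[(1S,4R)-1-methyl-2-oxo-4-(prop-1-en-2-yl)cyclohexyl]propanoate, via imine 6 (not isolated), via Michael adduct imine 7 (not isolated)
Conditions: (i) 4, toluene, reflux, Dean–Stark; (ii) 5, THF, 40 °C; (iii) 20% aq. AcOH, rt
Reagents that add atoms: water (O)
Why: d'Angelo asymmetric Michael addition: imine 6 reacts through its more substituted secondary enamine tautomer in a compact aza-ene-type transition state with internal N–H transfer, the (R)-1-phenylethyl group steers the acrylate to the face that puts the propanoate arm trans to the isopropenyl group (a pairing precedented on dihydrocarvone itself), and mild acid hydrolysis of 7 should free the ketone with the quaternary centre set as (1S).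

Step 3
Reactants: 8 methyl 3-[(1S,4R)-1-methyl-2-oxo-4-(prop-1-en-2-yl)cyclohexyl]propanoate
Product: 9 methyl 3-[(1S,4R)-4-(2-hydroxypropan-2-yl)-1-methyl-2-oxocyclohexyl]propanoate
Conditions: Co(acac)2 (0.2 equiv), PhSiH3 (2.5 equiv), O2 (1 atm), THF, rt
Reagents that add atoms: dioxygen (O=O)
Why: Mukaiyama hydration: cobalt-hydride hydrogen-atom transfer to the 1,1-disubstituted alkene gives the tertiary radical, which is trapped by O2 and reduced to the Markovnikov tertiary alcohol while ketone and ester stay inert; no stereocentre is formed.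

Step 4
Reactants: 9 methyl 3-[(1S,4R)-4-(2-hydroxypropan-2-yl)-1-methyl-2-oxocyclohexyl]propanoate
Product: 10 methyl 3-[(1S,4R)-1-methyl-2-oxo-4-{2-[(triethylsilyl)oxy]propan-2-yl}cyclohexyl]propanoate
Conditions: TESOTf (1.3 equiv), 2,6-lutidine (2.5 equiv), CH2Cl2, −78 → −40 °C
Reagents that add atoms: triethylsilyl trifluoromethanesulfonate (CC[Si](CC)(CC)OS(=O)(=O)C(F)(F)F)
Why: Silylation with a silyl triflate and 2,6-lutidine is the standard way to cap hindered tertiary alcohols and at −78 °C is faster than enol silylation of the ketone; the TES ether removes the hydroxyl as a nucleophile toward the cations of step 10 and falls to fluoride at the end.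

Step 5
Reactants: 10 methyl 3-[(1S,4R)-1-methyl-2-oxo-4-{2-[(triethylsilyl)oxy]propan-2-yl}cyclohexyl]propanoate
Product: 11 methyl 3-[(1S,4R)-1-methyl-2-methylidene-4-{2-[(triethylsilyl)oxy]propan-2-yl}cyclohexyl]propanoate
Conditions: Ph3PCH3Br (2.2 equiv), KOt-Bu (2.0 equiv), THF, 0 °C → rt
Reagents that add atoms: methyltriphenylphosphonium bromide (C[P+](c1ccccc1)(c1ccccc1)c1ccccc1.[Br-])
Why: Wittig methylenation: the non-stabilised ylide adds to the ketone much faster than to the methyl ester, and neither the quaternary carbon nor the β-stereocentre can epimerise under the basic conditions.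

Step 6
Reactants: 11 methyl 3-[(1S,4R)-1-methyl-2-methylidene-4-{2-[(triethylsilyl)oxy]propan-2-yl}cyclohexyl]propanoate
Product: 12 3-[(1S,4R)-1-methyl-2-methylidene-4-{2-[(triethylsilyl)oxy]propan-2-yl}cyclohexyl]propanoic acid
Conditions: LiOH·H2O (3 equiv), THF–MeOH–H2O (3:1:1), rt; then 0.5 M HCl to pH 4, 0 °C
Reagents that add atoms: lithium hydroxide ([Li+].[OH-])
Why: Ester saponification with LiOH leaves the tertiary TES ether and the 1,1-disubstituted alkene untouched, and the cold, mild acidification should avoid desilylation and alkene migration.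

Step 7
Reactants: 13 honokiol
Product: 14 3',5-diallyl-4'-[(tert-butyldimethylsilyl)oxy]-[1,1'-biphenyl]-2-ol (4'-O-TBS-honokiol)
Conditions: TBSCl (1.0 equiv), imidazole (2.2 equiv), CH2Cl2, −20 → 0 °C
Reagents that add atoms: tert-butyldimethylsilyl chloride (CC(C)(C)[Si](C)(C)Cl)
Why: Silylation with one equivalent of TBSCl/imidazole should favour the 4'-hydroxyl, which is flanked only by an allyl CH2, over the 2-hydroxyl, which is shielded by the twisted neighbouring ring; the regioisomer and the bis-silyl ether are separable and can be recycled with fluoride.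

Step 8
Reactants: 12 3-[(1S,4R)-1-methyl-2-methylidene-4-{2-[(triethylsilyl)oxy]propan-2-yl}cyclohexyl]propanoic acid; 14 4'-O-TBS-honokiol
Product: 15 3',5-diallyl-4'-[(tert-butyldimethylsilyl)oxy]-[1,1'-biphenyl]-2-yl 3-[(1S,4R)-1-methyl-2-methylidene-4-{2-[(triethylsilyl)oxy]propan-2-yl}cyclohexyl]propanoate
Conditions: DCC (1.2 equiv), DMAP (0.2 equiv), CH2Cl2, 0 °C → rt
Reagents that add atoms: none
Why: Steglich esterification (DCC activation, DMAP acyl transfer) makes the hindered C–O bond as an ordinary aryl ester, so no substitution at a tertiary carbon is ever required; alkenes and both silyl ethers are inert.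

Step 9
Reactants: 15 aryl ester
Product: 16 tert-butyl({3',5-diallyl-2-[(4-{(1S,4R)-1-methyl-2-methylidene-4-[2-(triethylsilyloxy)propan-2-yl]cyclohexyl}but-1-en-2-yl)oxy]-[1,1'-biphenyl]-4'-yl}oxy)dimethylsilane (aryl enol ether)
Conditions: Tebbe reagent (1.5 equiv, 0.5 M in toluene), pyridine (0.5 equiv), THF, −40 °C → rt; 15% aq. NaOH quench; basic Al2O3
Reagents that add atoms: Tebbe reagent (C[Al-]1(C)C[Ti]([Cl+]1)(C2C=CC=C2)C3C=CC=C3)
Why: Tebbe methylenation: the titanium methylidene undergoes [2+2] addition to the ester carbonyl and cycloreversion to the enol ether, a transformation established for aryl esters, while the C=C bonds can only undergo degenerate methylene exchange; the base quench and alumina filtration protect the acid-labile product.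

Step 10
Reactants: 16 aryl enol ether
Product: 17 tert-butyl{[3',5-diallyl-2-({(2R,4aS,7R,8aS)-2,4a-dimethyl-7-[2-(triethylsilyloxy)propan-2-yl]decahydronaphthalen-2-yl}oxy)-[1,1'-biphenyl]-4'-yl]oxy}dimethylsilane (bis-silyl ether of the target)
Conditions: Et3SiH (10 equiv), CF3CO2H (2 equiv), CH2Cl2, −78 → −20 °C; Et3N quench
Reagents that add atoms: none
Why: Trifluoroacetic acid protonates the terminal carbon of the aryl enol ether, by far the most basic of the five C=C bonds, to give an aryloxy-stabilised cation at C-2; the CH2 terminus of the exocyclic C-8a methylene adds to it (new C1–C2 bond) and the resulting tertiary C-8a cation takes hydride from triethylsilane, which leaves as triethylsilyl trifluoroacetate. The closest known reaction types are Prins-type cation–olefin carbocyclisations started from enol ethers or ketals onto 1,1-disubstituted alkenes, and the ionic hydrogenation of tertiary cations with Et3SiH/CF3CO2H. Ring C1–C2–C3–C4–C4a–C8a closes in a 6-endo-trig mode with respect to the alkene, through a chair that keeps the existing ring in the conformer with axial C-4a methyl and equatorial silyloxyisopropyl group, so that C-2 reaches the alkene face anti to that methyl. C-2: the chair places the small O-aryl group axial and CH3 equatorial, which gives (2R), and because the closure can revert by fragmentation of the C-8a cation, the same more stable arrangement is also favoured under equilibration. C-8a: hydride should enter axially, anti to the adjacent axial C-4a methyl, on the trajectory that leads directly to the chair trans-decalin, giving (8aS). The step needs ring closure to outrun hydride capture of the C-2 cation (secured by the intramolecular six-membered closure onto a nucleophilic 1,1-disubstituted alkene) and hydride capture of the C-8a cation to outrun proton loss, methyl shift and attack by the free ortho carbon of the aryloxy ring (secured by a large excess of silane at low temperature; the bridged chroman from such an attack would press the arene edge against the axial C-7 hydrogen), while the two silyl ethers keep both hydroxyl groups from trapping either cation.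

Step 11
Reactants: 17 bis-silyl ether of the target
Product: 18 3',5-diallyl-2-{[(2R,4aS,7R,8aS)-7-(2-hydroxypropan-2-yl)-2,4a-dimethyldecahydronaphthalen-2-yl]oxy}-[1,1'-biphenyl]-4'-ol (CNP0342687.1)
Conditions: TBAF (5 equiv), THF, rt → 45 °C
Reagents that add atoms: none
Why: Fluoride-induced desilylation should remove the aryl TBS ether at room temperature and the tertiary TES ether on gentle warming without touching the tertiary aryl ether, the allyl groups or any stereocentre.

**Compound list**

1 | (R)-carvone | CC1=CC[C@@H](C(C)=C)CC1=O | starting material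
2 | lithium (5R)-2-methyl-5-(prop-1-en-2-yl)cyclohex-1-en-1-olate | [Li+].[O-]C1=C(C)CC[C@@H](C(C)=C)C1 | intermediate (not isolated)
3 | (5R)-2-methyl-5-(prop-1-en-2-yl)cyclohexan-1-one (dihydrocarvone, C-2 epimers) | CC1CC[C@@H](C(C)=C)CC1=O | intermediate
4 | (R)-1-phenylethylamine | C[C@@H](N)c1ccccc1 | starting material
5 | methyl acrylate | C=CC(=O)OC | starting material
6 | (5R)-2-methyl-N-[(1R)-1-phenylethyl]-5-(prop-1-en-2-yl)cyclohexan-1-imine | CC1CC[C@@H](C(C)=C)CC1=N[C@H](C)c1ccccc1 | intermediate (not isolated)
7 | methyl 3-[(1S,4R)-1-methyl-2-{[(1R)-1-phenylethyl]imino}-4-(prop-1-en-2-yl)cyclohexyl]propanoate | COC(=O)CC[C@]1(C)CC[C@@H](C(C)=C)CC1=N[C@H](C)c1ccccc1 | intermediate (not isolated)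
8 | methyl 3-[(1S,4R)-1-methyl-2-oxo-4-(prop-1-en-2-yl)cyclohexyl]propanoate | COC(=O)CC[C@]1(C)CC[C@@H](C(C)=C)CC1=O | intermediate
9 | methyl 3-[(1S,4R)-4-(2-hydroxypropan-2-yl)-1-methyl-2-oxocyclohexyl]propanoate | COC(=O)CC[C@]1(C)CC[C@@H](C(C)(C)O)CC1=O | intermediate
10 | methyl 3-[(1S,4R)-1-methyl-2-oxo-4-{2-[(triethylsilyl)oxy]propan-2-yl}cyclohexyl]propanoate | COC(=O)CC[C@]1(C)CC[C@@H](C(C)(C)O[Si](CC)(CC)CC)CC1=O | intermediate
11 | methyl 3-[(1S,4R)-1-methyl-2-methylidene-4-{2-[(triethylsilyl)oxy]propan-2-yl}cyclohexyl]propanoate | COC(=O)CC[C@]1(C)CC[C@@H](C(C)(C)O[Si](CC)(CC)CC)CC1=C | intermediate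
12 | 3-[(1S,4R)-1-methyl-2-methylidene-4-{2-[(triethylsilyl)oxy]propan-2-yl}cyclohexyl]propanoic acid | OC(=O)CC[C@]1(C)CC[C@@H](C(C)(C)O[Si](CC)(CC)CC)CC1=C | intermediate
13 | honokiol (3',5-diallyl-[1,1'-biphenyl]-2,4'-diol) | C=CCc1ccc(O)c(-c2ccc(O)c(CC=C)c2)c1 | starting material
14 | 3',5-diallyl-4'-[(tert-butyldimethylsilyl)oxy]-[1,1'-biphenyl]-2-ol | C=CCc1ccc(O)c(-c2ccc(O[Si](C)(C)C(C)(C)C)c(CC=C)c2)c1 | intermediate
15 | 3',5-diallyl-4'-[(tert-butyldimethylsilyl)oxy]-[1,1'-biphenyl]-2-yl 3-[(1S,4R)-1-methyl-2-methylidene-4-{2-[(triethylsilyl)oxy]propan-2-yl}cyclohexyl]propanoate | C=CCc1ccc(OC(=O)CC[C@]3(C)CC[C@@H](C(C)(C)O[Si](CC)(CC)CC)CC3=C)c(-c2ccc(O[Si](C)(C)C(C)(C)C)c(CC=C)c2)c1 | intermediate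
16 | aryl enol ether: 2-aryloxybut-1-ene carrying the (1S,4R)-1-methyl-2-methylidene-4-(2-triethylsilyloxypropan-2-yl)cyclohexyl group at C-4, aryl = 3',5-diallyl-4'-(TBS-oxy)biphenyl-2-yl | C=CCc1ccc(OC(=C)CC[C@]3(C)CC[C@@H](C(C)(C)O[Si](CC)(CC)CC)CC3=C)c(-c2ccc(O[Si](C)(C)C(C)(C)C)c(CC=C)c2)c1 | intermediate
17 | bis-silyl ether of the target, (2R,4aS,7R,8aS)-decalin with 4'-O-TBS and tertiary O-TES | C=CCc1ccc(O[C@]2(C)CC[C@]3(C)CC[C@@H](C(C)(C)O[Si](CC)(CC)CC)C[C@H]3C2)c(-c2ccc(O[Si](C)(C)C(C)(C)C)c(CC=C)c2)c1 | intermediate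
18 | 3',5-diallyl-2-{[(2R,4aS,7R,8aS)-7-(2-hydroxypropan-2-yl)-2,4a-dimethyldecahydronaphthalen-2-yl]oxy}-[1,1'-biphenyl]-4'-ol | C=CCc1ccc(O[C@]2(C)CC[C@]3(C)CC[C@@H](C(C)(C)O)C[C@H]3C2)c(-c2ccc(O)c(CC=C)c2)c1 | target

**Step count and risks**

Total step count: 11. Longest linear sequence: 10 steps (1–6 and 8–11, from (R)-carvone); step 7 is the one-step side branch from honokiol.

Steps most likely to fail:

1. Step 10. What may go wrong: hydride transfer to the C-2 oxocarbenium ion before the ring closes; capture of the C-8a cation by the free ortho carbon of the aryloxy ring (Friedel–Crafts closure to a bridged chroman) or its decay by proton loss faster than hydride transfer; hydride delivery syn to the angular methyl; closure with O-aryl equatorial. The fallback answers the Friedel–Crafts interception with a blocking group. It sets out from 14 and returns at 17. NBS with catalytic diisopropylamine (CH2Cl2, −78 → 0 °C) should brominate the only free position ortho to the free phenol and give 3-bromo-4'-O-TBS-honokiol F1. DCC/DMAP coupling with acid 12 would give the bromo aryl ester F2, and Tebbe methylenation the bromo aryl enol ether F3. The same CF3CO2H/Et3SiH closure would then give the brominated decalin ether F4, whose aryloxy ring has no free ortho carbon within reach of C-8a and is less nucleophilic. Bromine–lithium exchange (t-BuLi, THF, −78 °C) and a methanol quench rejoin the route at 17.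

2. Step 7. What may go wrong: poor site selectivity, i.e. silylation of the 2-hydroxyl or of both phenols. The fallback masks the 4'-hydroxyl through its ortho allyl group. It sets out from 13 and returns at 15. Iodoetherification (I2, NaHCO3, MeCN, 0 °C) can only engage the 4'-hydroxyl, the one phenol with an ortho allyl group, and should give 4-allyl-2-[2-(iodomethyl)-2,3-dihydrobenzofuran-5-yl]phenol F5 with the 2-hydroxyl free. DCC/DMAP coupling with 12 gives the masked aryl ester F6. Zinc dust (NH4Cl, EtOH) reopens the β-iodo ether to the 4'-hydroxy aryl ester F7 with its allyl group restored, and TBSCl/imidazole returns to 15.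

3. Step 5. What may go wrong: slow ylide addition at the carbonyl next to the quaternary carbon, so that enolisation and ylide attack on the methyl ester compete. The fallback merges both methylenations. It sets out from 10 and returns at 16. Saponification (LiOH, then mild acid) gives the keto acid F8, and DCC/DMAP coupling with 14 gives the keto aryl ester F9. An excess of Tebbe reagent, which methylenates hindered enolisable ketones without base as well as esters, should install both methylene groups in one operation and rejoin the route at 16.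

Further compounds
F1 | step 10 | 3',5-diallyl-3-bromo-4'-[(tert-butyldimethylsilyl)oxy]-[1,1'-biphenyl]-2-ol | C=CCc1cc(Br)c(O)c(-c2ccc(O[Si](C)(C)C(C)(C)C)c(CC=C)c2)c1
F2 | step 10 | 3-bromo analogue of aryl ester 15 | C=CCc1cc(Br)c(OC(=O)CC[C@]2(C)CC[C@@H](C(C)(C)O[Si](CC)(CC)CC)CC2=C)c(-c3ccc(O[Si](C)(C)C(C)(C)C)c(CC=C)c3)c1
F3 | step 10 | 3-bromo analogue of aryl enol ether 16 | C=CCc1cc(Br)c(OC(=C)CC[C@]2(C)CC[C@@H](C(C)(C)O[Si](CC)(CC)CC)CC2=C)c(-c3ccc(O[Si](C)(C)C(C)(C)C)c(CC=C)c3)c1
F4 | step 10 | 3-bromo analogue of bis-silyl ether 17 | C=CCc1cc(Br)c(O[C@]2(C)CC[C@]3(C)CC[C@@H](C(C)(C)O[Si](CC)(CC)CC)C[C@H]3C2)c(-c4ccc(O[Si](C)(C)C(C)(C)C)c(CC=C)c4)c1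
F5 | step 7 | 4-allyl-2-[2-(iodomethyl)-2,3-dihydro-1-benzofuran-5-yl]phenol (both configurations at the dihydrofuran carbon) | C=CCc1ccc(O)c(-c2ccc3OC(CI)Cc3c2)c1
F6 | step 7 | 4-allyl-2-[2-(iodomethyl)-2,3-dihydro-1-benzofuran-5-yl]phenyl ester of acid 12 | C=CCc1ccc(OC(=O)CC[C@]2(C)CC[C@@H](C(C)(C)O[Si](CC)(CC)CC)CC2=C)c(-c3ccc4OC(CI)Cc4c3)c1
F7 | step 7 | 3',5-diallyl-4'-hydroxy-[1,1'-biphenyl]-2-yl ester of acid 12 | C=CCc1ccc(OC(=O)CC[C@]2(C)CC[C@@H](C(C)(C)O[Si](CC)(CC)CC)CC2=C)c(-c3ccc(O)c(CC=C)c3)c1
F8 | step 5 | 3-[(1S,4R)-1-methyl-2-oxo-4-{2-[(triethylsilyl)oxy]propan-2-yl}cyclohexyl]propanoic acid | OC(=O)CC[C@]1(C)CC[C@@H](C(C)(C)O[Si](CC)(CC)CC)CC1=O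
F9 | step 5 | 3',5-diallyl-4'-[(tert-butyldimethylsilyl)oxy]-[1,1'-biphenyl]-2-yl ester of keto acid F8 | C=CCc1ccc(OC(=O)CC[C@]2(C)CC[C@@H](C(C)(C)O[Si](CC)(CC)CC)CC2=O)c(-c3ccc(O[Si](C)(C)C(C)(C)C)c(CC=C)c3)c1
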